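## The problem

The target is a 3,3''-biflavanone: two 2-(4-methoxyphenyl)chroman-4-ones joined by a single bond between C3 and C3''. C2, C3, C3'' and C2'' form one chain of four contiguous stereocentres, the inner two α to the C4 and C4'' ketones and the outer two each carrying an aryl group and the ring oxygen. All four centres are S and both pyranone rings are 2,3-cis, the less stable arrangement. C3 and C3'' are enolisable, and C2 and C2'' are 4-methoxybenzylic ethers that open by retro-oxa-Michael reaction under base and ionise under acid, so the centres must be set late, kinetically, and then handled under neutral conditions only. Within one ring, C2 and C3 can be set as a pair by a syn addition to a C2=C3 bond; across C3–C3'' nothing resident can steer the first event, so the relation between the halves must come from a reagent, and the first pair of centres then either supports or opposes the second addition. The halves differ only at O7 (hydroxyl) and O7'' (methyl ether), so a symmetric dimerisation would need a statistical differentiation later; the two rings A must be distinct from the start. The three phenols, two of them chelated to the ketones, need protecting groups that leave without acid or base. The feature that opens the route is that C4–C3–C3''–C4'' is a succinyl unit flanked by two ortho-oxygenated rings A, and that C2 and C2'' are each bonded both to O1 or O1'' and to an α-carbon of this 1,4-dione: each C2–C3 bond joins a ketone α-carbon to an aroyl carbon that can be handed over from the neighbouring ring A oxygen.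

## Retrosynthesis

**19 to 18 (three phenolic O–H bonds).** The free phenols of target 19 are traced back to the benzyl ethers of 18. Benzyl is preferred to silyl, acyl or acetal groups because it leaves by hydrogenolysis in a neutral medium, the only kind the cis centres tolerate, and because it is distinct from the three permanent methyl ethers. The forward step must cleave three O–CH2Ph bonds without touching the benzylic C2–O1 and C2''–O1'' bonds.

**18 to 17 (the C–H bonds at C2, C3, C2'' and C3'').** All four stereocentres are removed at once by going back to the flat 3,3''-biflavone 17. The neighbouring cuts are worse: ring closure by oxa-Michael addition, or joining two flavanones at C3, would pass through enolates and deliver the trans rings. A syn addition of H2 is the one operation whose mechanism puts H2 and H3 on the same face. Compound 17 has no stereocentre and is robust. The forward reaction must add H2 to two tetrasubstituted C2=C3 bonds from the 2Si,3Re face of each, under catalyst control.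

**17 to 16 (O1–C2 and O1''–C2'').** Each γ-pyrone is opened at its enol ether bond, giving the bis(β-diketone) 16 with two free ortho-phenols. This is the standard retron of a flavone and costs only two molecules of water. The forward cyclodehydration must be faster than furan formation between any two of the four carbonyl groups.

**16 to 15 (C2–C3 and C2''–C3'', the key cut).** Both aroyl–Cα bonds are cut and the 4-methoxybenzoyl groups are returned to the ring A oxygens, giving the bis(ester) 15 of a 1,4-diaryl-1,4-dione. An intermolecular Claisen acylation of the dione would have to choose between C and O, between mono- and polyacylation, and between two nearly equal α-positions. The intramolecular acyl shift delivers each aroyl group to the α-carbon of its own half through a six-membered transition state. The precursor has lost two C–C bonds and carries C3–C3'' as a plain CH2–CH2 unit. The forward reaction must run twice in one molecule.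

**15 to 13 and 14 (two aryl ester C–O bonds).** The esters are cut to the bis(phenol) 13 and two equivalents of 4-methoxybenzoyl chloride 14. This is ordinary O-acylation; the base only has to be too weak to enolise the ketones.

**13 to 12 (two O–H bonds masked as methoxymethyl ethers).** The ortho-hydroxyls of 13 cannot be free while the central bond is made, because an ortho-hydroxy phenacyl bromide closes to a benzofuranone. They also cannot yet carry the aroyl groups, because an enolate next to an aryl ester would rearrange prematurely. The MOM ethers of 12 survive enolate chemistry and leave under mild acid that spares benzyl ethers.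

**12 to 5 and 10 (the central C3–C3'' bond).** The CH2–CH2 bond is cut between the enolate of methyl ketone 5 and the phenacyl bromide 10. A Friedel–Crafts acylation of two phloroglucinol ethers with a succinic acid derivative would have to find the position between a hydroxyl and an ether rather than the one para to the hydroxyl, would expose benzyl ethers to a strong Lewis acid, and would have to pass a γ-keto acid chloride that tends to react as a lactol chloride. An oxidative coupling of two different enolates would be statistical. Assigning one half as nucleophile and the other as electrophile makes the unsymmetrical dione by construction. Both fragments are simple acetophenones.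

**10 to 8 to 7 to 6, and 5 to 3 to 1 (C–Br, O–MOM and O–benzyl bonds).** Bromide 10 comes from ketone 8 by α-bromination through its silyl enol ether 9, which keeps bromine off the electron-rich ring. Ketones 8 and 5 come from the chelated phenols 7 and 3 with chloromethyl methyl ether 4. Phenol 7 comes from the commercial acetophenone 6 with one equivalent of benzyl bromide 2, and phenol 3 from the commercial acetophenone 1 with two equivalents of 2. The hydrogen bond of one ortho-hydroxyl to the acetyl group is the selectivity element: it leaves exactly that oxygen free for the later ester.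

## Roads not taken

**Alternative 1:** The cut removes C3–C3'' and both C2–O bonds and leads to two molecules of 4-methoxycinnamic acid A1. In the forward step, anodic oxidation (graphite, Bu4NBF4, 2,6-lutidine, acetonitrile/hexafluoroisopropanol) joins the two α-carbons, and each carboxylate traps the benzylic cation of the other half to give the cis-fused bislactone A2.
- Merits: one step from a cheap acid builds the whole aryl–C3–C3–aryl chain, including the hindered central bond, with the relative configuration fixed by the bicycle and no protecting groups.
- Weak points for this target: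
  - The oxygen on C2 is a carboxylate oxygen, not the ring A oxygen. Each benzylic C–O bond would have to be broken and remade as an aryl ether at a 4-methoxybenzylic carbon that ionises easily, so the configuration set in A2 is not safely carried over.
  - The two different rings A would have to be added as hindered aryl nucleophiles to two equivalent lactone carbonyls of a C2-symmetric compound, which is statistical.
  - The electrolysis is achiral, so A2 is racemic.
- Comparison: this road is clearly shorter to the carbon chain and better at the central bond than step 6 of the chosen plan. The chosen plan sets against it that the true O1–C2 connectivity and two differentiated rings A are present from early on, and that absolute configuration is addressed by a catalyst rather than a resolution.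

**Alternative 2:** The cut is C2–C3 of the 5,7-dihydroxy half only. The precursor is diazo ketone A3, in which the ring A oxygen carries a 4-methoxybenzyl group and the diazo carbon is already bonded to C3 of a chromone. In the forward step, dirhodium tetrakis[N-phthaloyl-tert-leucinate] (a divalent rhodium carboxylate) forms the carbene, which inserts into a benzylic ether C–H bond and closes ring C, giving the cis-flavanone–chromone A4.
- Merits: C2 and C3 of one half are set in a C–C bond-forming step by a chiral catalyst, a reaction type with precedent in closing 2-aryl oxygen heterocycles; no hindered alkene has to be hydrogenated in that half.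
- Weak points for this target:
  - Only one half is solved. A4 lacks the 2''-aryl group and both centres of the second ring, which would need conjugate arylation of a 3-substituted chromone and a cis-selective protonation next to an epimerisable cis-flavanone.
  - The insertion must form a six-membered ring in competition with attack of the carbene on the adjacent chromone carbonyl oxygen and on silyl ether C–H bonds.
  - A3 needs a long linear preparation with two kinds of protecting group.
- Comparison: for the first ring this road has better-founded stereocontrol than the hydrogenation of the chosen plan. The chosen plan sets against it that both halves are handled by the same operations, that C3–C3'' and both aryl groups are in place before any stereocentre exists, and that fewer steps are needed.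

**Alternative 3:** The cut is O1–C8a and C4–C4a in both halves. The precursors are the diol bis(N-methoxy-N-methylamide) A5, which carries all four stereocentres on an open chain, and two equivalents of the aryne released from silylaryl triflate A6. In the forward step, CsF frees the aryne, each alkoxide adds to the aryne carbon remote from the benzyloxy group, and the resulting aryl anion is acylated by the neighbouring amide, closing both pyranone rings to the tetra-O-benzyl cis,cis-biflavanone A7.
- Merits: the most convergent road; the centres are set by acyclic chemistry before the rings exist, so no hindered tetrasubstituted alkene has to be hydrogenated, and the aryne regiochemistry gives the 5,7-pattern by itself. If A5 is available as one stereoisomer, this road is better than the chosen one in stereocontrol and convergence.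
- Weak points for this target:
  - A7 has two identical rings A, whereas the target has a methyl ether at O7'' only. That means a late statistical mono-methylation among four phenols, or a statistical cross-annulation with two arynes.
  - The alkoxide of a β-hydroxy amide under fluoride is prone to retro-aldol cleavage, and the α-carbons to epimerisation.
  - A5, with four contiguous centres on a succinamide, is itself an unsolved intermediate.
- Comparison: the chosen plan sets against it rings A that are differentiated by construction, classical reactions up to the biflavone, and a stereochemical problem concentrated in one step that can be studied separately.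

Key step: step 9

## Assumptions

- 1-(2,6-Dihydroxy-4-methoxyphenyl)ethanone 6 is taken as a purchasable compound; it is otherwise one selective O4-methylation away from 1.
- The (R,R) enantiomer of the imidazolinium salt in step 11 is assumed to deliver H2 to the 2Si,3Re face of each C2=C3 bond; if the sense is the opposite, the (S,S) salt is used.
- A non-isolated compound is numbered when it is made by one reagent and consumed by a reagent or reactant added afterwards; half-reacted species of a twofold reaction with one reagent are not numbered.
- Steps 1 and 8 each consume two equivalents of a numbered reactant (2 and 14); the second equivalent is entered under "Reagents that add atoms" so that each equation balances.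

## Route

Step 1
Reactants: 1 1-(2,4,6-trihydroxyphenyl)ethanone; 2 benzyl bromide
Product: 3 1-[2,4-bis(benzyloxy)-6-hydroxyphenyl]ethanone
Conditions: K2CO3, DMF, 60 °C (2.1 equiv of 2 in all)
Reagents that add atoms: benzyl bromide, BrCc1ccccc1 (the second equivalent of 2)
Why: Twofold Williamson ether synthesis that consumes two equivalents of 2; the hydroxyl chelated to the acetyl carbonyl is the least nucleophilic, so O4 and one ortho oxygen should be alkylated and the chelated one left free. C-benzylation of the phloroglucinol ring is the known competitor and is limited by the weak base and moderate temperature.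

Step 2
Reactants: 3 1-[2,4-bis(benzyloxy)-6-hydroxyphenyl]ethanone; 4 chloromethyl methyl ether
Product: 5 1-[2,4-bis(benzyloxy)-6-(methoxymethoxy)phenyl]ethanone
Conditions: NaH, DMF, 0 °C to rt
Reagents that add atoms: none
Why: O-alkylation of the sodium phenoxide (Williamson type); NaH breaks the chelate, and the resulting MOM ether is stable to enolate chemistry and removable with mild acid.

Step 3
Reactants: 6 1-(2,6-dihydroxy-4-methoxyphenyl)ethanone; 2 benzyl bromide
Product: 7 1-[2-(benzyloxy)-6-hydroxy-4-methoxyphenyl]ethanone
Conditions: K2CO3, acetone, reflux (1.05 equiv of 2)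
Reagents that add atoms: none
Why: Williamson ether synthesis on one of two equivalent hydroxyls; after the first alkylation the remaining hydroxyl is locked in the chelate, which should stop the reaction at the mono-ether.

Step 4
Reactants: 7 1-[2-(benzyloxy)-6-hydroxy-4-methoxyphenyl]ethanone; 4 chloromethyl methyl ether
Product: 8 1-[2-(benzyloxy)-4-methoxy-6-(methoxymethoxy)phenyl]ethanone
Conditions: NaH, DMF, 0 °C to rt
Reagents that add atoms: none
Why: Same O-alkylation of a sodium phenoxide as in step 2.

Step 5
Reactants: 8 1-[2-(benzyloxy)-4-methoxy-6-(methoxymethoxy)phenyl]ethanone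
Product: 10 1-[2-(benzyloxy)-4-methoxy-6-(methoxymethoxy)phenyl]-2-bromoethanone, via trimethylsilyl enol ether 9 (not isolated)
Conditions: LiN(SiMe3)2, Me3SiCl, THF, −78 °C; then NBS, −78 to 0 °C
Reagents that add atoms: N-bromosuccinimide, O=C1CCC(=O)N1Br; chlorotrimethylsilane, C[Si](C)(C)Cl (its silyl group is carried only by intermediate 9)
Why: α-Bromination of a ketone through its silyl enol ether; the enol ether is far more nucleophilic than the trioxygenated ring, so bromine should go to the CH2 carbon and not to C3 or C5 of the arene.

Step 6
Reactants: 5 1-[2,4-bis(benzyloxy)-6-(methoxymethoxy)phenyl]ethanone; 10 1-[2-(benzyloxy)-4-methoxy-6-(methoxymethoxy)phenyl]-2-bromoethanone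
Product: 12 1-[2,4-bis(benzyloxy)-6-(methoxymethoxy)phenyl]-4-[2-(benzyloxy)-4-methoxy-6-(methoxymethoxy)phenyl]butane-1,4-dione, via lithium enolate 11 (not isolated)
Conditions: LiN(SiMe3)2, THF, −78 °C; then 10, DMPU, −78 to −20 °C
Reagents that add atoms: none
Why: SN2 alkylation of a methyl ketone lithium enolate by a phenacyl bromide, which forms the CH2–CH2 bond that becomes C3–C3''. The carbonyl of 10 is shielded by two ortho substituents, which should disfavour the competing addition to C=O.

Step 7
Reactants: 12 1-[2,4-bis(benzyloxy)-6-(methoxymethoxy)phenyl]-4-[2-(benzyloxy)-4-methoxy-6-(methoxymethoxy)phenyl]butane-1,4-dione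
Product: 13 1-[2,4-bis(benzyloxy)-6-hydroxyphenyl]-4-[2-(benzyloxy)-6-hydroxy-4-methoxyphenyl]butane-1,4-dione
Conditions: HCl (cat.), MeOH/THF, 45 °C
Reagents that add atoms: none
Why: Acid-catalysed acetal exchange (MOM removal); MOM ethers ortho to a ketone cleave readily, benzyl and methyl ethers are inert, and the mild acid should not yet close the 1,4-dione to a furan.

Step 8
Reactants: 13 1-[2,4-bis(benzyloxy)-6-hydroxyphenyl]-4-[2-(benzyloxy)-6-hydroxy-4-methoxyphenyl]butane-1,4-dione; 14 4-methoxybenzoyl chloride
Product: 15 1-[2,4-bis(benzyloxy)-6-(4-methoxybenzoyloxy)phenyl]-4-[2-(benzyloxy)-4-methoxy-6-(4-methoxybenzoyloxy)phenyl]butane-1,4-dione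
Conditions: pyridine, DMAP (cat.), CH2Cl2, 0 °C to rt (2.5 equiv of 14 in all)
Reagents that add atoms: 4-methoxybenzoyl chloride, COc1ccc(C(=O)Cl)cc1 (the second equivalent of 14)
Why: Twofold O-acylation of the two phenols with an acid chloride under nucleophilic catalysis, one equivalent of 14 per phenol, the usual preparation of Baker–Venkataraman substrates; pyridine is too weak a base to enolise the ketones, so no acyl shift occurs here.

Step 9
Reactants: 15 1-[2,4-bis(benzyloxy)-6-(4-methoxybenzoyloxy)phenyl]-4-[2-(benzyloxy)-4-methoxy-6-(4-methoxybenzoyloxy)phenyl]butane-1,4-dione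
Product: 16 1-[2,4-bis(benzyloxy)-6-hydroxyphenyl]-4-[2-(benzyloxy)-6-hydroxy-4-methoxyphenyl]-2,3-bis(4-methoxybenzoyl)butane-1,4-dione
Conditions: KOt-Bu (6 equiv), THF, argon, 0 to 40 °C; then AcOH, 0 °C
Reagents that add atoms: none
Why: Baker–Venkataraman rearrangement, run on both halves in one flask. KOt-Bu forms the enolate at C3 (and then at C3''), the enolate carbon adds to the carbonyl of the 4-methoxybenzoate on the ortho oxygen through a six-membered cyclic transition state, and the tetrahedral 2-oxido-2-arylchromanone adduct expels the ring A phenoxide, so that C2–C3 and C2''–C3'' are formed and both phenols are set free. The closest known reaction is the rearrangement of 2-aroyloxypropiophenones and other α-substituted 2-aroyloxyaryl ketones on the way to 3-substituted flavones. Each transfer is pulled forward by deprotonation of the new 2-substituted 1,3-diketone, which is why at least four equivalents of base are consumed and six are used. No ring stays closed in this step, so no mode of closure has to be named; the only cyclic species is the transient tetrahedral adduct. No lasting stereocentre is made: C3 and C3'' become the CH carbons of β-diketones, and 16 is taken on as a mixture of tautomers and diastereomers that step 10 levels. The step needs C-acylation at C3 and C3'' by the ester of the same half rather than acyl transfer between molecules, to tert-butoxide or to oxygen; the ortho placement of ester and enolate, which makes the six-membered pathway the fastest one available, secures this. Furan formation from the 1,4-dione and retro-Claisen cleavage are held back by the aprotic, hydroxide-free basic medium and the cold AcOH quench.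

Step 10
Reactants: 16 1-[2,4-bis(benzyloxy)-6-hydroxyphenyl]-4-[2-(benzyloxy)-6-hydroxy-4-methoxyphenyl]-2,3-bis(4-methoxybenzoyl)butane-1,4-dione
Product: 17 5,7-bis(benzyloxy)-3-[5-(benzyloxy)-7-methoxy-2-(4-methoxyphenyl)-4-oxo-4H-chromen-3-yl]-2-(4-methoxyphenyl)-4H-chromen-4-one
Conditions: TsOH·H2O (0.2 equiv), toluene, 80 °C
Reagents that add atoms: none
Why: Acid-catalysed cyclodehydration of ortho-hydroxyaryl β-diketones to chromones, the usual second stage of a flavone synthesis; each phenol adds to the adjacent 4-methoxybenzoyl carbonyl and loss of water gives the aromatic γ-pyrone. Because 3-substituted diketones of this kind rest largely as the ring-closed hemiketals, dehydration to 17 should outrun furan formation.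

Step 11
Reactants: 17 5,7-bis(benzyloxy)-3-[5-(benzyloxy)-7-methoxy-2-(4-methoxyphenyl)-4-oxo-4H-chromen-3-yl]-2-(4-methoxyphenyl)-4H-chromen-4-one
Product: 18 (2S,3S)-5,7-bis(benzyloxy)-3-[(2S,3S)-5-(benzyloxy)-7-methoxy-2-(4-methoxyphenyl)-4-oxo-3,4-dihydro-2H-chromen-3-yl]-2-(4-methoxyphenyl)-2,3-dihydro-4H-chromen-4-one
Conditions: Ru(cod)(2-methylallyl)2 (10 mol%), 1,3-bis[(R)-1-(1-naphthyl)ethyl]imidazolinium tetrafluoroborate (20 mol%), KOt-Bu (20 mol%), catalyst preformed in hexane at 70 °C; H2 (100 bar), toluene, 40 °C
Reagents that add atoms: none
Why: Proposed new method: the ruthenium N-heterocyclic carbene catalyst made from Ru(cod)(2-methylallyl)2 and this C2-symmetric imidazolinylidene is known to add H2 syn and enantioselectively to the trisubstituted C2=C3 bond of flavones and 2-substituted chromones and to hydrogenate substituted furans and benzofurans; here the same reaction type is asked to reduce the two tetrasubstituted C2=C3 bonds of a 3,3''-linked biflavone, which has not been shown. Each pyranone C=C is the same polarised vinylogous ester as in a flavone, the metal delivers both hydrogens to one face so that H2 and H3 end up cis in each ring, and the ligand selects the 2Si,3Re face of each C2=C3 bond so that both rings come out (2S,3S); since the catalyst chooses the face of each of two nearly identical chromones, the (2S,3S,2''S,3''S) isomer should dominate over the heterochiral one. Benzyl ethers, arenes and the doubly flanked C4 ketones should react more slowly than the conjugated C=C, and no free base is left after catalyst formation, which protects the enolisable C3 and C3''.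

Step 12
Reactants: 18 (2S,3S)-5,7-bis(benzyloxy)-3-[(2S,3S)-5-(benzyloxy)-7-methoxy-2-(4-methoxyphenyl)-4-oxo-3,4-dihydro-2H-chromen-3-yl]-2-(4-methoxyphenyl)-2,3-dihydro-4H-chromen-4-one
Product: 19 (2S,3S)-5,7-dihydroxy-3-[(2S,3S)-5-hydroxy-7-methoxy-2-(4-methoxyphenyl)-4-oxo-3,4-dihydro-2H-chromen-3-yl]-2-(4-methoxyphenyl)-2,3-dihydro-4H-chromen-4-one
Conditions: H2 (1 atm), 10% Pd on carbon, EtOAc/MeOH, rt
Reagents that add atoms: none
Why: Hydrogenolysis of benzyl aryl ethers under neutral conditions; aryl ketones and methyl ethers are inert at one atmosphere, and with neither acid nor base present the four stereocentres should be left as set.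

## Compound list

1 | 1-(2,4,6-trihydroxyphenyl)ethanone | CC(=O)c1c(O)cc(O)cc1O | starting material
2 | benzyl bromide | BrCc1ccccc1 | starting material
3 | 1-[2,4-bis(benzyloxy)-6-hydroxyphenyl]ethanone | CC(=O)c1c(O)cc(OCc2ccccc2)cc1OCc1ccccc1 | intermediate
4 | chloromethyl methyl ether | COCCl | starting material
5 | 1-[2,4-bis(benzyloxy)-6-(methoxymethoxy)phenyl]ethanone | CC(=O)c1c(OCOC)cc(OCc2ccccc2)cc1OCc1ccccc1 | intermediate
6 | 1-(2,6-dihydroxy-4-methoxyphenyl)ethanone | CC(=O)c1c(O)cc(OC)cc1O | starting material
7 | 1-[2-(benzyloxy)-6-hydroxy-4-methoxyphenyl]ethanone | CC(=O)c1c(O)cc(OC)cc1OCc1ccccc1 | intermediate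
8 | 1-[2-(benzyloxy)-4-methoxy-6-(methoxymethoxy)phenyl]ethanone | CC(=O)c1c(OCOC)cc(OC)cc1OCc1ccccc1 | intermediate
9 | ({1-[2-(benzyloxy)-4-methoxy-6-(methoxymethoxy)phenyl]ethenyl}oxy)trimethylsilane | C=C(O[Si](C)(C)C)c1c(OCOC)cc(OC)cc1OCc1ccccc1 | intermediate (not isolated)
10 | 1-[2-(benzyloxy)-4-methoxy-6-(methoxymethoxy)phenyl]-2-bromoethanone | O=C(CBr)c1c(OCOC)cc(OC)cc1OCc1ccccc1 | intermediate
11 | lithium 1-[2,4-bis(benzyloxy)-6-(methoxymethoxy)phenyl]ethenolate | [Li+].[O-]C(=C)c1c(OCOC)cc(OCc2ccccc2)cc1OCc1ccccc1 | intermediate (not isolated)
12 | 1-[2,4-bis(benzyloxy)-6-(methoxymethoxy)phenyl]-4-[2-(benzyloxy)-4-methoxy-6-(methoxymethoxy)phenyl]butane-1,4-dione | COCOc1cc(OCc2ccccc2)cc(OCc2ccccc2)c1C(=O)CCC(=O)c1c(OCOC)cc(OC)cc1OCc1ccccc1 | intermediate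
13 | 1-[2,4-bis(benzyloxy)-6-hydroxyphenyl]-4-[2-(benzyloxy)-6-hydroxy-4-methoxyphenyl]butane-1,4-dione | Oc1cc(OCc2ccccc2)cc(OCc2ccccc2)c1C(=O)CCC(=O)c1c(O)cc(OC)cc1OCc1ccccc1 | intermediate
14 | 4-methoxybenzoyl chloride | COc1ccc(C(=O)Cl)cc1 | starting material
15 | 1-[2,4-bis(benzyloxy)-6-(4-methoxybenzoyloxy)phenyl]-4-[2-(benzyloxy)-4-methoxy-6-(4-methoxybenzoyloxy)phenyl]butane-1,4-dione | COc1ccc(C(=O)Oc2cc(OCc3ccccc3)cc(OCc3ccccc3)c2C(=O)CCC(=O)c2c(OC(=O)c3ccc(OC)cc3)cc(OC)cc2OCc2ccccc2)cc1 | intermediate (precursor of the key step)
16 | 1-[2,4-bis(benzyloxy)-6-hydroxyphenyl]-4-[2-(benzyloxy)-6-hydroxy-4-methoxyphenyl]-2,3-bis(4-methoxybenzoyl)butane-1,4-dione (configuration at the two CH carbons not defined; tautomer mixture) | COc1ccc(C(=O)C(C(=O)c2c(O)cc(OCc3ccccc3)cc2OCc2ccccc2)C(C(=O)c2ccc(OC)cc2)C(=O)c2c(O)cc(OC)cc2OCc2ccccc2)cc1 | intermediate (product of the key step)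
17 | 5,7-bis(benzyloxy)-3-[5-(benzyloxy)-7-methoxy-2-(4-methoxyphenyl)-4-oxo-4H-chromen-3-yl]-2-(4-methoxyphenyl)-4H-chromen-4-one | COc1ccc(-c2oc3cc(OCc4ccccc4)cc(OCc4ccccc4)c3c(=O)c2-c2c(-c3ccc(OC)cc3)oc3cc(OC)cc(OCc4ccccc4)c3c2=O)cc1 | intermediate
18 | (2S,3S)-5,7-bis(benzyloxy)-3-[(2S,3S)-5-(benzyloxy)-7-methoxy-2-(4-methoxyphenyl)-4-oxo-3,4-dihydro-2H-chromen-3-yl]-2-(4-methoxyphenyl)-2,3-dihydro-4H-chromen-4-one (both rings 2,3-cis) | COc1ccc([C@H]2Oc3cc(OCc4ccccc4)cc(OCc4ccccc4)c3C(=O)[C@H]2[C@@H]2C(=O)c3c(OCc4ccccc4)cc(OC)cc3O[C@@H]2c2ccc(OC)cc2)cc1 | intermediate
19 | (2S,3S)-5,7-dihydroxy-3-[(2S,3S)-5-hydroxy-7-methoxy-2-(4-methoxyphenyl)-4-oxo-3,4-dihydro-2H-chromen-3-yl]-2-(4-methoxyphenyl)-2,3-dihydro-4H-chromen-4-one (both rings 2,3-cis) | COc1ccc([C@H]2Oc3cc(O)cc(O)c3C(=O)[C@H]2[C@@H]2C(=O)c3c(O)cc(OC)cc3O[C@@H]2c2ccc(OC)cc2)cc1 | target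

## Step count and least certain steps

Total: 12 steps. Longest linear sequence: 10 steps (steps 3 to 12, from 6); the branch from 1 runs through 9 steps.

**On step 11 (labelled step, least certain).**
- What may go wrong: the catalyst may not turn over on a tetrasubstituted C=C flanked by an aryl group and a second chromone. The C3–C3'' axis of 17 may rotate slowly, so that one atropisomeric form is a mismatched substrate. After the first ring is reduced, its two new centres may oppose the catalyst in the second ring, giving poor facial selectivity between the halves. Over-reduction of the ketones, or epimerisation at C3 by traces of base, would erode the result further.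
- Fallback with known chemistry: it sets out from 17 and uses heterogeneous syn-hydrogenation over Pd on carbon (H2, EtOAc/AcOH), which reduces both chromone C=C bonds and removes the benzyl groups in one operation. This gives the stereoisomer mixture of the free cis,cis-biflavanone F1 (the racemate containing 19, plus the heterochiral diastereomer). Preparative chromatography on a chiral stationary phase then isolates the (2S,3S,2''S,3''S) isomer, and the route is rejoined at 19.

**On step 9 (key step).**
- What may go wrong: the second acyl shift may stall, because the second enolate has to form next to an already anionic diketonate. Acyl transfer to tert-butoxide, or retro-Claisen cleavage of the first-formed diketone, could then compete.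
- Fallback: it sets out from 13 and leaves the acyl shift aside. The lithium polyanion of 13 (excess LiN(SiMe3)2, THF, −78 °C) is C-aroylated directly with two equivalents of 14, coming back to the route at 16 without any new compound (F0).

**On step 6.**
- What may go wrong: proton transfer from the more acidic bromoketone to the enolate, a second alkylation of the product, and addition to the carbonyl of 10 followed by epoxide closure.
- Fallback: it sets out from 5 and replaces the simple enolate by a stabilised one. Carboxylation with NaH and diallyl carbonate gives allyl 3-[2,4-bis(benzyloxy)-6-(methoxymethoxy)phenyl]-3-oxopropanoate F2. Its K2CO3-mediated alkylation with 10 in acetone gives the allyl 2-(2-aryl-2-oxoethyl)-3-aryl-3-oxopropanoate F3. Deallylation with decarboxylation by Pd(PPh3)4 and morpholine in THF then comes back to the route at 12.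

**On step 10.**
- What may go wrong: furan formation between two of the four carbonyl groups under acid, and acid-induced loss of the benzyl groups peri to the carbonyls.
- Fallback: it sets out from 16 and avoids acid. The ring-closed bis(hemiketal) tautomer, 5,7-bis(benzyloxy)-3-[5-(benzyloxy)-2-hydroxy-7-methoxy-2-(4-methoxyphenyl)-4-oxochroman-3-yl]-2-hydroxy-2-(4-methoxyphenyl)chroman-4-one F4, is activated with methanesulfonyl chloride and triethylamine in CH2Cl2 at 0 °C. β-Elimination of the sulfonates from these β-ketol units comes back to the route at 17.

**On step 12.**
- What may go wrong: hydrogenolysis of the benzylic C2–O1 and C2''–O1'' bonds with ring opening, or epimerisation at C3 and C3'' on the catalyst surface in the alcohol co-solvent.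
- Fallback: it sets out from 18 and removes the benzyl groups without hydrogen, using BCl3 and pentamethylbenzene in CH2Cl2 at −78 °C, which leaves the three methyl ethers in place. It comes back to the route at 19 without any new compound (F0).

## Further compounds

F1 | step 11 | 5,7-dihydroxy-3-[5-hydroxy-7-methoxy-2-(4-methoxyphenyl)-4-oxochroman-3-yl]-2-(4-methoxyphenyl)chroman-4-one, both rings 2,3-cis, mixture of the racemate of 19 and the heterochiral diastereomer (drawn without configuration) | COc1ccc(C2Oc3cc(O)cc(O)c3C(=O)C2C2C(=O)c3c(O)cc(OC)cc3OC2c2ccc(OC)cc2)cc1
F0 | step 9 | none | none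
F2 | step 6 | allyl 3-[2,4-bis(benzyloxy)-6-(methoxymethoxy)phenyl]-3-oxopropanoate | C=CCOC(=O)CC(=O)c1c(OCOC)cc(OCc2ccccc2)cc1OCc1ccccc1
F3 | step 6 | allyl 2-{2-[2-(benzyloxy)-4-methoxy-6-(methoxymethoxy)phenyl]-2-oxoethyl}-3-[2,4-bis(benzyloxy)-6-(methoxymethoxy)phenyl]-3-oxopropanoate (racemic) | C=CCOC(=O)C(CC(=O)c1c(OCOC)cc(OC)cc1OCc1ccccc1)C(=O)c1c(OCOC)cc(OCc2ccccc2)cc1OCc1ccccc1
F4 | step 10 | 5,7-bis(benzyloxy)-3-[5-(benzyloxy)-2-hydroxy-7-methoxy-2-(4-methoxyphenyl)-4-oxochroman-3-yl]-2-hydroxy-2-(4-methoxyphenyl)chroman-4-one (bis(hemiketal) tautomer of 16, configuration not defined) | COc1ccc(C2(O)Oc3cc(OCc4ccccc4)cc(OCc4ccccc4)c3C(=O)C2C2C(=O)c3c(OCc4ccccc4)cc(OC)cc3OC2(O)c2ccc(OC)cc2)cc1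
F0 | step 12 | none | none
A1 | alternative 1 | (E)-4-methoxycinnamic acid | COc1ccc(/C=C/C(=O)O)cc1
A2 | alternative 1 | exo,exo-2,6-bis(4-methoxyphenyl)-3,7-dioxabicyclo[3.3.0]octane-4,8-dione | COc1ccc([C@H]2OC(=O)[C@H]3[C@@H]2C(=O)O[C@@H]3c2ccc(OC)cc2)cc1
A3 | alternative 2 | 2-diazo-1-[2-(4-methoxybenzyloxy)-4,6-bis(tert-butyldimethylsilyloxy)phenyl]-2-[5-(tert-butyldimethylsilyloxy)-7-methoxy-4-oxo-4H-chromen-3-yl]ethanone | COc1ccc(COc2cc(O[Si](C)(C)C(C)(C)C)cc(O[Si](C)(C)C(C)(C)C)c2C(=O)C(=[N+]=[N-])c2coc3cc(OC)cc(O[Si](C)(C)C(C)(C)C)c3c2=O)cc1
A4 | alternative 2 | (2S,3S)-5,7-bis(tert-butyldimethylsilyloxy)-3-[5-(tert-butyldimethylsilyloxy)-7-methoxy-4-oxo-4H-chromen-3-yl]-2-(4-methoxyphenyl)chroman-4-one (2,3-cis) | COc1ccc([C@H]2Oc3cc(O[Si](C)(C)C(C)(C)C)cc(O[Si](C)(C)C(C)(C)C)c3C(=O)[C@H]2c2coc3cc(OC)cc(O[Si](C)(C)C(C)(C)C)c3c2=O)cc1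
A5 | alternative 3 | 2,3-bis[hydroxy(4-methoxyphenyl)methyl]-N,N'-dimethoxy-N,N'-dimethylbutanediamide, C2-symmetric stereoisomer that maps onto the target | COc1ccc([C@@H](O)[C@@H](C(=O)N(C)OC)[C@H](C(=O)N(C)OC)[C@H](O)c2ccc(OC)cc2)cc1
A6 | alternative 3 | 3,5-bis(benzyloxy)-2-(trimethylsilyl)phenyl trifluoromethanesulfonate | C[Si](C)(C)c1c(OS(=O)(=O)C(F)(F)F)cc(OCc2ccccc2)cc1OCc1ccccc1
A7 | alternative 3 | (2S,3S)-5,7-bis(benzyloxy)-3-[(2S,3S)-5,7-bis(benzyloxy)-2-(4-methoxyphenyl)-4-oxochroman-3-yl]-2-(4-methoxyphenyl)chroman-4-one (both rings 2,3-cis) | COc1ccc([C@H]2Oc3cc(OCc4ccccc4)cc(OCc4ccccc4)c3C(=O)[C@H]2[C@@H]2C(=O)c3c(OCc4ccccc4)cc(OCc4ccccc4)cc3O[C@@H]2c2ccc(OC)cc2)cc1
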